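**Retrosynthetic overview**

1. The target is a 2,4-cis (2R,4R) 4-arylflavan (ring A = benzo ring of the chroman, ring B = 2-aryl group, ring C = pyran ring, ring D = acylphloroglucinol ring). It is reached from its tetra-O-benzyl ether by one final hydrogenolysis, so the whole skeleton and both stereocenters come from a single step.
2. Key disconnection: ring C is cut at C2–C3 and at C4–C4a. This gives a cationic 2-oxadiene (an O-aryl oxocarbenium ion, C2=O1(+)–C8a=C4a, carrying rings A and B) and a two-carbon partner, the vinyl group C3=C4 of an ortho-hydroxystyrene on ring D that already bears the 9-phenylnonanoyl chain. They are joined by a formal [4+2] annulation under chiral phosphoric acid catalysis (an asymmetric oxa-Povarov reaction).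
3. Enabling feature: C2 lies between O1 and the para-oxygenated ring B, so the C2=O1 oxocarbenium ion forms easily. C4a of ring A is para to O7 and ortho to O1, so it closes the ring. C4 is benzylic to ring D, whose oxygens ortho and para to C4 make C3 of the styrene nucleophilic and whose free ortho-hydroxyl docks onto the chiral phosphate.
4. Precursors: the oxocarbenium ion comes from a symmetric bis(aryloxy) acetal, made in one step from 4-(benzyloxy)benzaldehyde and two equivalents of 3-(benzyloxy)phenol. The styrene comes from phloroglucinol by acylation, formylation, selective dibenzylation and Wittig methylenation.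
5. Ring order: rings A, B, D and the terminal phenyl are bought as such; ring C is the only ring formed, in the key step.

Key step: step 6

Assumption: 9-phenylnonanoic acid is taken as a catalogue compound.
Assumption: the sense of induction of the chiral phosphoric acid in step 6 cannot be derived safely in advance; whichever enantiomer of the acid delivers the drawn product is taken, as judged from the first run.

**Step 1**
Reactants: 1 phloroglucinol, 2 9-phenylnonanoic acid
Product: 3 9-phenyl-1-(2,4,6-trihydroxyphenyl)nonan-1-one
Conditions: 1 (1.5 equiv), BF3·OEt2 (promoter and solvent), 90 °C; aqueous NaOAc work-up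
Reagents that add atoms: none
Why: Friedel–Crafts acylation of the very electron-rich phloroglucinol by the BF3-activated carboxylic acid; the first acyl group deactivates the ring, so the reaction should stop at the monoketone, and the unactivated terminal phenyl cannot compete.

**Step 2**
Reactants: 3 9-phenyl-1-(2,4,6-trihydroxyphenyl)nonan-1-one
Product: 4 2,4,6-trihydroxy-3-(9-phenylnonanoyl)benzaldehyde
Conditions: POCl3 (1.1 equiv), DMF (3 equiv), EtOAc, 0 °C to rt; then H2O, 60 °C
Reagents that add atoms: N,N-dimethylformamide CN(C)C=O; water O
Why: Vilsmeier–Haack formylation; the two free ring positions of 3 are equivalent, so only one monoformyl product can form, and the new formyl group deactivates the ring against a second formylation.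

**Step 3**
Reactants: 4 2,4,6-trihydroxy-3-(9-phenylnonanoyl)benzaldehyde
Product: 5 4,6-bis(benzyloxy)-2-hydroxy-3-(9-phenylnonanoyl)benzaldehyde
Conditions: BnBr (2.1 equiv), K2CO3 (2.2 equiv), DMF, 0 °C to rt
Reagents that add atoms: benzyl bromide BrCc1ccccc1
Why: Williamson ether synthesis; the hydroxyl between the formyl and the acyl group is hydrogen-bonded to a carbonyl on either side and is the most hindered, so the other two hydroxyls should be benzylated first and this one stays free.

**Step 4**
Reactants: 5 4,6-bis(benzyloxy)-2-hydroxy-3-(9-phenylnonanoyl)benzaldehyde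
Product: 6 1-[4,6-bis(benzyloxy)-3-ethenyl-2-hydroxyphenyl]-9-phenylnonan-1-one
Conditions: Ph3PCH3Br (2.6 equiv), KOtBu (2.5 equiv), THF, 0 °C to rt; aqueous NH4Cl
Reagents that add atoms: methyltriphenylphosphonium bromide C[P+](c1ccccc1)(c1ccccc1)c1ccccc1.[Br-]
Why: Wittig methylenation; the first equivalent of ylide deprotonates the phenol, the aldehyde then reacts, and the di-ortho-substituted aryl ketone conjugated to the phenoxide is too hindered and too electron-rich to compete.

**Step 5**
Reactants: 7 4-(benzyloxy)benzaldehyde, 8 3-(benzyloxy)phenol (two equivalents, one for each aryloxy group of the acetal)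
Product: 10 4-(benzyloxy)benzaldehyde bis[3-(benzyloxy)phenyl] acetal, via benzal chloride 9 (not isolated)
Conditions: SOCl2 (1.5 equiv), DMF (cat.), CH2Cl2, 0 °C to rt, evaporate; then 8 (2.2 equiv), NaH (2.3 equiv), THF/DMF, 0 °C to rt; chromatography on Et3N-deactivated silica
Reagents that add atoms: 3-(benzyloxy)phenol (second equivalent of 8) Oc1cccc(OCc2ccccc2)c1
Why: Vilsmeier-type dichlorination of the aromatic aldehyde gives the benzal chloride, whose two chlorides are then displaced one after the other by two molecules of the phenoxide in SN1-like Williamson substitutions helped by the para-benzyloxy group; the acid-labile acetal is formed and handled under basic conditions only, and it has no stereocenter because the two aryloxy groups are identical.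

**Step 6**
Reactants: 6 1-[4,6-bis(benzyloxy)-3-ethenyl-2-hydroxyphenyl]-9-phenylnonan-1-one, 10 4-(benzyloxy)benzaldehyde bis[3-(benzyloxy)phenyl] acetal
Product: 13 1-{4,6-bis(benzyloxy)-3-[(2R,4R)-7-(benzyloxy)-2-[4-(benzyloxy)phenyl]-3,4-dihydro-2H-chromen-4-yl]-2-hydroxyphenyl}-9-phenylnonan-1-one, via oxocarbenium ion 11 (not isolated), via benzylic cation 12 (not isolated)
Conditions: 10 (1.3 equiv), TRIP [3,3'-bis(2,4,6-triisopropylphenyl)-1,1'-binaphthalene-2,2'-diyl hydrogen phosphate] (10 mol %, its enantiomer chosen for the (2R,4R)-chroman), 4 Å MS, toluene, −40 to −20 °C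
Reagents that add atoms: none
Why: Proposed new method: the chiral phosphoric acid protonates one aryloxy oxygen of the symmetric acetal 10 (ionisation in either sense gives the same ion), 3-(benzyloxy)phenol leaves, and the E-configured O-aryl oxocarbenium ion 11 is held as a contact ion pair by the chiral phosphate, which can also accept a hydrogen bond from the free ortho-phenol of styrene 6; the terminal CH2 of 6 then adds to C2 (Prins-type addition) to give the benzylic cation 12, an O-protonated ortho-quinone methide, and C4a of ring A closes onto C4 by Friedel–Crafts alkylation. The closest known reaction types are the Lewis-acid-promoted oxa-Povarov reaction of O-aryl oxocarbenium ions with styrenes, which gives 2,4-cis chromans, and the chiral-phosphoric-acid-catalysed Povarov reaction of N-aryl imines with 2-hydroxystyrenes, which gives cis-2,4-diaryl tetrahydroquinolines in high enantiomeric purity through the same double contact of the phosphate with heterodiene and phenol; what is new is the transfer of this bifunctional ion-pair control to an oxocarbenium ion that has no N–H donor. Ring C is closed as a formal inverse-electron-demand [4+2] cycloaddition, stepwise or highly asynchronous, the second bond by 6-exo-trig attack of the arene carbon on the quinone methide carbon. C2 is set in the first C–C bond formation by the chiral phosphate, which shields one face of the oxocarbenium ion, and C4 is set in the ring closure by the substrate through a chair-like transition state with both aryl groups pseudo-equatorial, which should give the 2,4-cis, hence (2R,4R), relationship. The step needs attack of the alkene and not of an arene on the cation, ring closure para to the benzyloxy group of ring A and not between its two oxygens, and no diversion of 6 by self-condensation or acetal exchange: the ortho,ortho,para-trioxygenated styrene is the best π-nucleophile present and is delivered inside the ion pair, the position between the two oxygens of ring A is the more hindered one, and the free hydroxyl of 6, flanked by the acyl-bearing and vinyl-bearing carbons, is a hindered and weak nucleophile, so acetal exchange at that oxygen should be slow and reversible.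

**Step 7**
Reactants: 13 1-{4,6-bis(benzyloxy)-3-[(2R,4R)-7-(benzyloxy)-2-[4-(benzyloxy)phenyl]-3,4-dihydro-2H-chromen-4-yl]-2-hydroxyphenyl}-9-phenylnonan-1-one
Product: 14 1-{2,4,6-trihydroxy-3-[(2R,4R)-7-hydroxy-2-(4-hydroxyphenyl)-3,4-dihydro-2H-chromen-4-yl]phenyl}-9-phenylnonan-1-one (CNP0175574.1)
Conditions: H2 (1 atm), 10 % Pd/C, EtOAc/MeOH 1:1, rt
Reagents that add atoms: none
Why: Hydrogenolysis of the four aryl benzyl ethers on palladium; the neutral conditions keep the acid-labile C2–O1 bond closed, so C2 and C4 keep their configuration, and the chelated, hindered aryl ketone should be reduced much more slowly than the benzyl ethers are cleaved.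

**Compound list**

1 | phloroglucinol (benzene-1,3,5-triol) | Oc1cc(O)cc(O)c1 | starting material
2 | 9-phenylnonanoic acid | OC(=O)CCCCCCCCc1ccccc1 | starting material
3 | 9-phenyl-1-(2,4,6-trihydroxyphenyl)nonan-1-one | O=C(CCCCCCCCc1ccccc1)c1c(O)cc(O)cc1O | intermediate
4 | 2,4,6-trihydroxy-3-(9-phenylnonanoyl)benzaldehyde | O=C(CCCCCCCCc1ccccc1)c1c(O)cc(O)c(C=O)c1O | intermediate
5 | 4,6-bis(benzyloxy)-2-hydroxy-3-(9-phenylnonanoyl)benzaldehyde | O=C(CCCCCCCCc1ccccc1)c1c(OCc2ccccc2)cc(OCc2ccccc2)c(C=O)c1O | intermediate
6 | 1-[4,6-bis(benzyloxy)-3-ethenyl-2-hydroxyphenyl]-9-phenylnonan-1-one | O=C(CCCCCCCCc1ccccc1)c1c(OCc2ccccc2)cc(OCc2ccccc2)c(C=C)c1O | intermediate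
7 | 4-(benzyloxy)benzaldehyde | O=Cc1ccc(OCc2ccccc2)cc1 | starting material
8 | 3-(benzyloxy)phenol | Oc1cccc(OCc2ccccc2)c1 | starting material
9 | 1-(benzyloxy)-4-(dichloromethyl)benzene (benzal chloride, not isolated) | ClC(Cl)c1ccc(OCc2ccccc2)cc1 | intermediate
10 | 4-(benzyloxy)benzaldehyde bis[3-(benzyloxy)phenyl] acetal | C(Oc1cccc(OCc2ccccc2)c1)(Oc1cccc(OCc2ccccc2)c1)c1ccc(OCc2ccccc2)cc1 | intermediate
11 | (E)-[4-(benzyloxy)benzylidene][3-(benzyloxy)phenyl]oxonium ion, ion-paired with the chiral phosphate (not isolated) | c1ccc(COc2ccc(/C=[O+]/c3cccc(OCc4ccccc4)c3)cc2)cc1 | intermediate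
12 | (3R)-1-[4,6-bis(benzyloxy)-2-hydroxy-3-(9-phenylnonanoyl)phenyl]-3-[3-(benzyloxy)phenoxy]-3-[4-(benzyloxy)phenyl]propan-1-ylium, the O-protonated ortho-quinone methide (not isolated) | O=C(CCCCCCCCc1ccccc1)c1c(OCc2ccccc2)cc(OCc2ccccc2)c([CH+]C[C@H](c2ccc(OCc3ccccc3)cc2)Oc2cccc(OCc3ccccc3)c2)c1O | intermediate
13 | 1-{4,6-bis(benzyloxy)-3-[(2R,4R)-7-(benzyloxy)-2-[4-(benzyloxy)phenyl]-3,4-dihydro-2H-chromen-4-yl]-2-hydroxyphenyl}-9-phenylnonan-1-one | O=C(CCCCCCCCc1ccccc1)c1c(OCc2ccccc2)cc(OCc2ccccc2)c([C@@H]2C[C@H](c3ccc(OCc4ccccc4)cc3)Oc3cc(OCc4ccccc4)ccc32)c1O | intermediate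
14 | 1-{2,4,6-trihydroxy-3-[(2R,4R)-7-hydroxy-2-(4-hydroxyphenyl)-3,4-dihydro-2H-chromen-4-yl]phenyl}-9-phenylnonan-1-one (CNP0175574.1) | O=C(CCCCCCCCc1ccccc1)c1c(O)cc(O)c([C@@H]2C[C@H](c3ccc(O)cc3)Oc3cc(O)ccc32)c1O | target

**Step count and risks**

Total step count: 7. Longest linear sequence: 6 (steps 1, 2, 3, 4, 6, 7).

Steps most likely to fail:

Step 6 (Proposed new method). What may go wrong: poor facial selectivity on the oxocarbenium ion inside the ion pair, Friedel–Crafts alkylation of the arenes outrunning addition of the alkene, or acid-induced oligomerisation of the hydroxystyrene. The fallback uses known chemistry: a racemic annulation followed by resolution. It sets out from 6. The remaining phenol is benzylated (BnBr, K2CO3, DMF, 60 °C) to 1-[2,4,6-tris(benzyloxy)-3-ethenylphenyl]-9-phenylnonan-1-one F1. F1 and 10 are treated with SnCl4 in CH2Cl2 at −78 °C, the Lewis-acid oxa-Povarov reaction, which should give the racemic 2,4-cis chroman. This is the pentabenzyl ether 1-{2,4,6-tris(benzyloxy)-3-[(2R,4R)-7-(benzyloxy)-2-[4-(benzyloxy)phenyl]-3,4-dihydro-2H-chromen-4-yl]phenyl}-9-phenylnonan-1-one F2 together with its (2S,4S) mirror-image pentabenzyl ether F3. The two are separated by preparative chromatography on a chiral stationary phase, and the absolute configuration is assigned by circular dichroism or by X-ray analysis of a heavy-atom derivative. F2 is hydrogenolysed under the conditions of step 7, and the fallback comes back to the route at 14.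

Step 5. What may go wrong: hydrolysis or self-condensation of the electron-rich benzal chloride before the phenoxide arrives, C-alkylation of the phenoxide in place of O-alkylation, or loss of the acetal on purification. The fallback builds the acetal by oxidation in place of substitution and sets out from 8. It is alkylated with commercial 4-(benzyloxy)benzyl chloride (K2CO3, DMF, rt) to the ether 1-(benzyloxy)-3-{[4-(benzyloxy)benzyl]oxy}benzene F4. The para-alkoxybenzylic C–H of F4 is then oxidised with DDQ in dry CH2Cl2 over 4 Å MS at 0 °C in the presence of a second equivalent of 8. This is the oxidative acetalisation known for para-methoxybenzyl ethers, and it should give 10, where the fallback rejoins the route.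

Step 7. What may go wrong: over-reduction, either hydrogenolysis of the benzylic C2–O1 bond with opening of ring C or reduction of the aryl ketone, before the last benzyl ether is cleaved. The fallback is a non-reductive debenzylation and sets out from 13. It is treated with BCl3 and pentamethylbenzene as benzyl-cation scavenger in CH2Cl2 at −78 °C and quenched cold with MeOH, which should give 14 directly. The short contact time at low temperature is meant to keep the C2–O1 bond from ionising. This fallback makes no new compound: none F0.

**Further compounds**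

F1 | step 6 | 1-[2,4,6-tris(benzyloxy)-3-ethenylphenyl]-9-phenylnonan-1-one | O=C(CCCCCCCCc1ccccc1)c1c(OCc2ccccc2)cc(OCc2ccccc2)c(C=C)c1OCc1ccccc1
F2 | step 6 | 1-{2,4,6-tris(benzyloxy)-3-[(2R,4R)-7-(benzyloxy)-2-[4-(benzyloxy)phenyl]-3,4-dihydro-2H-chromen-4-yl]phenyl}-9-phenylnonan-1-one | O=C(CCCCCCCCc1ccccc1)c1c(OCc2ccccc2)cc(OCc2ccccc2)c([C@@H]2C[C@H](c3ccc(OCc4ccccc4)cc3)Oc3cc(OCc4ccccc4)ccc32)c1OCc1ccccc1
F3 | step 6 | 1-{2,4,6-tris(benzyloxy)-3-[(2S,4S)-7-(benzyloxy)-2-[4-(benzyloxy)phenyl]-3,4-dihydro-2H-chromen-4-yl]phenyl}-9-phenylnonan-1-one | O=C(CCCCCCCCc1ccccc1)c1c(OCc2ccccc2)cc(OCc2ccccc2)c([C@H]2C[C@@H](c3ccc(OCc4ccccc4)cc3)Oc3cc(OCc4ccccc4)ccc32)c1OCc1ccccc1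
F4 | step 5 | 1-(benzyloxy)-3-{[4-(benzyloxy)benzyl]oxy}benzene | c1ccccc1COc1ccc(COc2cccc(OCc3ccccc3)c2)cc1
F0 | step 7 | none | none
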